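## Analysis of the target

The target (26) is a linear trimer of three C6–C3 units. Ring A is a 1,2,4-trisubstituted arene carrying the (E)-3-hydroxyprop-1-enyl chain at C1, ring B is the middle arene and ring C is the free catechol. They are joined by two trans-3-aryl-2-(hydroxymethyl)-1,4-benzodioxane units: dioxane ring D (fused to ring A) and dioxane ring E (fused to ring B).

In both dioxane rings the regiochemistry is the same. The benzylic carbon (C7' in ring D, C7'' in ring E) is bound to the oxygen meta to the carbon substituent of the fused arene (O3 of ring A, O3' of ring B). The hydroxymethyl-bearing carbon (C8', C8'') is bound to the para oxygen (O4, O4').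

The four stereocentres form two trans diads that are locally mirror images: (7'R,8'R) in ring D and (7''S,8''S) in ring E. Ring B separates them, so neither diad can be relayed from the other, and one chiral reagent acting alike on both would give the wrong diastereomer.

Sensitive groups are the oxidation-prone catechol, the cinnamyl alcohol and the two p-oxybenzylic aryl ether bonds C7'–O3 and C7''–O3'. The last two ionise in strong acid and are cleaved by hydrogenolysis, which rules out benzyl ethers and a strongly acidic end game.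

The difficulty is therefore threefold: regiocontrol on two unsymmetrical catechols, absolute control of two remote diads of opposite sense, and a convergent union.

The feature this plan uses is that C7' and C7'' each carry one hydrogen, one ring oxygen and one aryl group. Exchanging that aryl group for a leaving group turns the carbon into the anomeric carbon of a cyclic O-aryl hemiacetal. Its only remaining stereocentre, C8' or C8'', is C2 of a glycerate ester (14 or 1), and both enantiomers of that ester can be bought. Each benzodioxane is thus treated as a C-aryl "glycoside", and the C7–aryl bond becomes the strategic bond.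

## Retrosynthetic reasoning

(TBS = tert-butyldimethylsilyl, TBDPS = tert-butyldiphenylsilyl.)

**26 ⇒ 25.** The four O–Si bonds are cut: two aryl TBS ethers on ring C and two primary TBDPS ethers on C9' and C9''. Silyl groups alone are used so that one fluoride treatment frees everything without hydrogenolysis or strong acid. The forward step must leave the alkene and both benzylic ether bonds untouched.

**25 ⇒ 23 + 24.** The bond between C1 of ring A and the propenyl chain is cut. The chain arrives late as the stannane 24 with its E geometry and free hydroxyl in place, so the acid-sensitive cinnamyl alcohol never meets the Lewis-acidic steps. The forward reaction is a neutral, fluoride-free Stille coupling on the ring A bromide of 23.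

**23 ⇒ 19 + 13 (through 20, 21 and 22).** The C7'–C1' bond between ring D and ring B is cut. This cut divides the trimer into two halves of similar size. It makes ring B a nucleophile (arylzinc 22 from bromide 13) and turns C7' into the anomeric carbon of chloride 20, made from lactol 19. The forward reaction must form the C–C bond at an acetal carbon and place ring B trans to the C8' substituent, under control of C8' alone.

**19 ⇒ 18 ⇒ 16 ⇒ 15 + 3, and 15 ⇒ 14.** The hemiacetal bond O3–C7' is opened to the ester 18. The phenol O3 is traced back to the formyl group of 16 by a Dakin-type oxidation. The O4–C8' bond is cut to the salicylaldehyde 3 and the hydroxy ester 15, joined forward by a Mitsunobu reaction with inversion. The hydroxyl of 3 is para to bromine and its formyl group meta, so the O3/O4 regiochemistry is fixed by the choice of 3. The stereocentre comes from 14.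

**13 ⇒ 7 + 9 (through 10, 11 and 12).** Ring E is cut in the same way at C7''–C1''. Lactol 7 gives the anomeric chloride 10, and the ring C bromide 9 gives arylzinc 12. The ring B bromide of 7 is carried through untouched and later becomes the nucleophilic site of 13.

**7 ⇒ 6 ⇒ 4 ⇒ 2 + 3, 2 ⇒ 1, and 9 ⇒ 8.** This is the same sequence as for 19 in the enantiomeric series, starting from 1. Compound 3 therefore serves as both ring A and ring B. Ring C comes from 8 by silylation.

## Alternatives that were turned down

**Alternative 1:** the textbook route.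
- Disconnection: both C–O bonds of each dioxane ring (C7–O3 and C8–O4), one ring after the other.
- Forward key step: Sharpless asymmetric epoxidation (Ti(Oi-Pr)4, diethyl tartrate, t-BuOOH) of the ring C cinnamyl alcohol gives epoxy alcohol A1. A ring B phenol with O4' blocked opens it at the benzylic carbon with inversion. After protecting-group changes, an intramolecular Mitsunobu reaction closes C8''–O4' with a second inversion.
- Why turned down:
  - The benzylic carbon of A1 is para to an oxygen, so the opening has strong SN1 character and configuration at C7'' can leak.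
  - Two phenols and two hydroxyls need orthogonal protection, which costs about seven operations per ring.
  - The C7–aryl bond is inherited from the cinnamyl alcohol. Ring D can only be started after a new cinnamyl alcohol has been built on the finished ring E unit, so the plan is strictly linear and has no convergent union.

**Alternative 2:** the biomimetic route.
- Disconnection: C7'–O3 and C8'–O4 of ring D in one step.
- Forward key step: oxidative coupling of the catechol of caffeyl alcohol A3 across the alkene of dimer A2, with Ag2O or a peroxidase and H2O2. A phenoxyl radical adds through O4 to C8' and the quinone methide closes with O3. An o-quinone hetero-Diels–Alder reaction is the polar variant.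
- Why turned down:
  - Nothing controls the absolute sense of ring D relative to the remote ring E, so both trans diastereomers are expected.
  - A2 and A3 each contain a catechol and a styrenyl alkene, so homo-coupling and oligomerisation compete.
  - The O3/O4 regiochemistry depends on whether the coupling is radical or polar.
  - A2 would itself need an enantioselective synthesis, so the step buys little.

**Alternative 3:** reduction with dynamic kinetic resolution.
- Disconnection: the aryl C–O bond C3'–O3' of ring E, after both stereocentres are set together.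
- Forward key step: asymmetric transfer hydrogenation of the racemic keto ester A4 (RuCl(p-cymene)[(R,R)-TsDPEN], HCO2H/Et3N) gives the syn hydroxy ester A5. CuI- or Pd(OAc)2-catalysed intramolecular etherification onto the ortho bromide then closes the ring with retention.
- Why turned down:
  - A5 is a β-hydroxy ester with an acidic α-hydrogen. The base and heat of the C–O coupling invite retro-aldol cleavage, epimerisation at C8'' and dehydration, so the ester must first be reduced and protected.
  - A secondary benzylic alkoxide on the metal has a β-hydrogen, so oxidation to the ketone competes.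
  - The C7–aryl bond is again made at the start of each unit, so the assembly is linear.
  - Each ring needs its own bromophenol with a masked aldehyde, which raises the step count above that of the chosen route.

Key step: step 11

Assumption: both enantiomers of methyl 2,3-dihydroxypropanoate (1 and 14) are taken as purchasable. If not, each is one acid-catalysed methanolysis away from the commercial methyl 2,2-dimethyl-1,3-dioxolane-4-carboxylate of the same descriptor.

## Route

Step 1
Reactants: 1 methyl (2R)-2,3-dihydroxypropanoate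
Product: 2 methyl (2R)-3-(TBDPSO)-2-hydroxypropanoate
Conditions: TBDPSCl, imidazole, CH2Cl2, 0 °C
Reagents that add atoms: tert-butyl(chloro)diphenylsilane (TBDPSCl), CC(C)(C)[Si](Cl)(c1ccccc1)c1ccccc1
Why: Selective silylation; the bulky silyl chloride should react at the primary hydroxyl and leave the hindered, less nucleophilic α-hydroxy ester hydroxyl free, and the stereocentre is not touched.

Step 2
Reactants: 2 methyl (2R)-3-(TBDPSO)-2-hydroxypropanoate; 3 5-bromo-2-hydroxybenzaldehyde
Product: 4 methyl (2S)-2-(4-bromo-2-formylphenoxy)-3-(TBDPSO)propanoate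
Conditions: PPh3, DIAD, toluene, 0 °C to rt
Reagents that add atoms: none
Why: Mitsunobu etherification of an α-hydroxy ester with an acidic ortho-formyl phenol; SN2 displacement of the oxyphosphonium group should invert C2 cleanly, so (R)-2 gives (S)-4. The oxygen para to bromine becomes O4' of ring B, bound to C8''.

Step 3
Reactants: 4 methyl (2S)-2-(4-bromo-2-formylphenoxy)-3-(TBDPSO)propanoate
Product: 6 methyl (2S)-2-(4-bromo-2-hydroxyphenoxy)-3-(TBDPSO)propanoate, via aryl formate 5 (not isolated)
Conditions: mCPBA, CH2Cl2, rt; aqueous wash; then MeOH, Et3N (cat.), 0 °C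
Reagents that add atoms: 3-chloroperoxybenzoic acid (mCPBA), OOC(=O)c1cccc(Cl)c1
Why: Baeyer–Villiger (Dakin-type) oxidation; the ortho-alkoxy aryl group migrates in the Criegee intermediate to give the aryl formate, which mild methanolysis cleaves. This unveils O3' meta to bromine; the conditions are too mild to epimerise the α-aryloxy ester.

Step 4
Reactants: 6 methyl (2S)-2-(4-bromo-2-hydroxyphenoxy)-3-(TBDPSO)propanoate
Product: 7 (3S)-7-bromo-3-[(TBDPSO)methyl]-2,3-dihydro-1,4-benzodioxin-2-ol (C2 anomers)
Conditions: i-Bu2AlH (DIBAL-H, 2.2 equiv), CH2Cl2, −78 °C; aqueous potassium sodium tartrate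
Reagents that add atoms: none
Why: Partial reduction of an α-alkoxy methyl ester; the chelated tetrahedral aluminate should hold the aldehyde oxidation level at −78 °C. On work-up the neighbouring phenol captures the aldehyde as the six-membered hemiacetal (6-exo-trig), which closes ring E and shields the epimerisable α-aryloxy aldehyde.

Step 5
Reactants: 8 4-bromobenzene-1,2-diol
Product: 9 4-bromo-1,2-bis(TBSO)benzene
Conditions: TBSCl, imidazole, DMF, rt
Reagents that add atoms: tert-butyl(chloro)dimethylsilane (TBSCl), CC(C)(C)[Si](C)(C)Cl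
Why: Standard double silylation of a catechol; the aryl silyl ethers tolerate organolithium and organozinc reagents and are removed by fluoride at the end.

Step 6
Reactants: 7 (3S)-7-bromo-3-[(TBDPSO)methyl]-2,3-dihydro-1,4-benzodioxin-2-ol; 9 4-bromo-1,2-bis(TBSO)benzene
Product: 13 (2S,3S)-6-bromo-3-[3,4-bis(TBSO)phenyl]-2-[(TBDPSO)methyl]-2,3-dihydro-1,4-benzodioxine, via anomeric chloride 10 (not isolated), via aryllithium 11 (not isolated), via arylzinc chloride 12 (not isolated)
Conditions: 7, (COCl)2, DMF (cat.), CH2Cl2, 0 °C, then evaporation; separately 9, n-BuLi, THF, −78 °C, then ZnCl2, −78 to 0 °C; chloride in toluene added at −40 °C, then rt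
Reagents that add atoms: none
Why: Vilsmeier-type chlorination gives the α-chloro ether, and ZnCl2-assisted substitution by the arylzinc (the C-aryl glycosylation reaction type known for cyclic α-chloro ethers and aryl-metal reagents) forms C7''–C1''. The aryl group should enter anti to the CH2OTBDPS group on C8'' to give the trans (2S,3S) ring; the zinc reagent leaves the ring B bromide untouched.

Step 7
Reactants: 14 methyl (2S)-2,3-dihydroxypropanoate
Product: 15 methyl (2S)-3-(TBDPSO)-2-hydroxypropanoate
Conditions: TBDPSCl, imidazole, CH2Cl2, 0 °C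
Reagents that add atoms: tert-butyl(chloro)diphenylsilane (TBDPSCl), CC(C)(C)[Si](Cl)(c1ccccc1)c1ccccc1
Why: Selective silylation of the primary hydroxyl, as in step 1, in the enantiomeric series.

Step 8
Reactants: 15 methyl (2S)-3-(TBDPSO)-2-hydroxypropanoate; 3 5-bromo-2-hydroxybenzaldehyde
Product: 16 methyl (2R)-2-(4-bromo-2-formylphenoxy)-3-(TBDPSO)propanoate
Conditions: PPh3, DIAD, toluene, 0 °C to rt
Reagents that add atoms: none
Why: Mitsunobu etherification with inversion, as in step 2; (S)-15 gives (R)-16. The oxygen para to bromine becomes O4 of ring A, bound to C8'.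

Step 9
Reactants: 16 methyl (2R)-2-(4-bromo-2-formylphenoxy)-3-(TBDPSO)propanoate
Product: 18 methyl (2R)-2-(4-bromo-2-hydroxyphenoxy)-3-(TBDPSO)propanoate, via aryl formate 17 (not isolated)
Conditions: mCPBA, CH2Cl2, rt; aqueous wash; then MeOH, Et3N (cat.), 0 °C
Reagents that add atoms: 3-chloroperoxybenzoic acid (mCPBA), OOC(=O)c1cccc(Cl)c1
Why: Baeyer–Villiger (Dakin-type) oxidation and formate methanolysis, as in step 3; this unveils O3 of ring A.

Step 10
Reactants: 18 methyl (2R)-2-(4-bromo-2-hydroxyphenoxy)-3-(TBDPSO)propanoate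
Product: 19 (3R)-7-bromo-3-[(TBDPSO)methyl]-2,3-dihydro-1,4-benzodioxin-2-ol (C2 anomers)
Conditions: i-Bu2AlH (DIBAL-H, 2.2 equiv), CH2Cl2, −78 °C; aqueous potassium sodium tartrate
Reagents that add atoms: none
Why: Partial ester reduction and spontaneous 6-exo-trig hemiacetal formation, as in step 4; this closes ring D with C8' fixed as R.

Step 11
Reactants: 19 (3R)-7-bromo-3-[(TBDPSO)methyl]-2,3-dihydro-1,4-benzodioxin-2-ol; 13 (2S,3S)-6-bromo-3-[3,4-bis(TBSO)phenyl]-2-[(TBDPSO)methyl]-2,3-dihydro-1,4-benzodioxine
Product: 23 (2R,3R)-6-bromo-3-{(2S,3S)-3-[3,4-bis(TBSO)phenyl]-2-[(TBDPSO)methyl]-2,3-dihydro-1,4-benzodioxin-6-yl}-2-[(TBDPSO)methyl]-2,3-dihydro-1,4-benzodioxine, via anomeric chloride 20 (not isolated), via aryllithium 21 (not isolated), via arylzinc chloride 22 (not isolated)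
Conditions: 19, (COCl)2, DMF (cat.), CH2Cl2, 0 °C, then evaporation; separately 13, n-BuLi, THF, −78 °C, then ZnCl2 (1.2 equiv), −78 to 0 °C; chloride (1.3 equiv) in toluene added at −40 °C, then rt
Reagents that add atoms: none
Why: The chloroiminium salt from (COCl)2 and DMF converts lactol 19 into the anomeric chloride 20; ZnCl2 assists ionisation of its C–Cl bond to a contact ion pair of the ring D 1,4-benzodioxin-2-ylium (aryl oxocarbenium) ion, which takes the aryl group from arylzinc 22 at C7' and forms the C7'–C1' bond that joins the two halves. The closest known reaction type is the substitution of cyclic α-chloro ethers (2-chlorotetrahydropyran, trans-2,3-dichloro-1,4-dioxane, glycosyl halides) by aryl Grignard and arylzinc reagents, that is, C-aryl glycosylation. No ring is closed here: ring D was closed in step 10 by 6-exo-trig hemiacetal formation and is carried through intact, and rings B, C and E arrive complete in 22. The new stereocentre C7' is controlled by the resident C8' centre: the aryl group should be delivered to the face of the flattened cation opposite the bulky CH2OTBDPS group (or, in the SN2-like limit, with inversion of the anomerically preferred pseudoaxial chloride), which gives the 7',8'-trans (2R,3R) ring, also the more stable diequatorial isomer. C8' no longer has an acidifying carbonyl neighbour and the weakly basic zinc reagent should not remove its proton, so the configuration bought with 14 is kept; C7'' and C8'' are not involved. The step needs chemoselectivity between two aryl bromides: lithium–bromine exchange is run on 13 alone, and transmetalation to zinc before 20 is added prevents halogen–metal exchange with the ring A bromide, which must survive for step 12. It also needs substitution to outrun loss of HCl to the 1,4-benzodioxine, which the low basicity of 22 and the low temperature should secure.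

Step 12
Reactants: 23 (2R,3R)-6-bromo-3-{(2S,3S)-3-[3,4-bis(TBSO)phenyl]-2-[(TBDPSO)methyl]-2,3-dihydro-1,4-benzodioxin-6-yl}-2-[(TBDPSO)methyl]-2,3-dihydro-1,4-benzodioxine; 24 (2E)-3-(tributylstannyl)prop-2-en-1-ol
Product: 25 (2E)-3-{(2R,3R)-3-{(2S,3S)-3-[3,4-bis(TBSO)phenyl]-2-[(TBDPSO)methyl]-2,3-dihydro-1,4-benzodioxin-6-yl}-2-[(TBDPSO)methyl]-2,3-dihydro-1,4-benzodioxin-6-yl}prop-2-en-1-ol
Conditions: Pd(PPh3)4 (5 mol %), toluene, 100 °C
Reagents that add atoms: none
Why: Stille coupling of an aryl bromide with an alkenylstannane under neutral, base-free and fluoride-free conditions, which the aryl silyl ethers tolerate; the E geometry is transferred from 24 with retention and no stereocentre is touched.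

Step 13
Reactants: 25 (2E)-3-{(2R,3R)-3-{(2S,3S)-3-[3,4-bis(TBSO)phenyl]-2-[(TBDPSO)methyl]-2,3-dihydro-1,4-benzodioxin-6-yl}-2-[(TBDPSO)methyl]-2,3-dihydro-1,4-benzodioxin-6-yl}prop-2-en-1-ol
Product: 26 (2E)-3-{(2R,3R)-3-[(2S,3S)-3-(3,4-dihydroxyphenyl)-2-(hydroxymethyl)-2,3-dihydro-1,4-benzodioxin-6-yl]-2-(hydroxymethyl)-2,3-dihydro-1,4-benzodioxin-6-yl}prop-2-en-1-ol
Conditions: Bu4NF (TBAF), AcOH (1:1), THF, 0 °C to rt, argon
Reagents that add atoms: none
Why: Fluoride-mediated cleavage of all four Si–O bonds in one operation; the acetic acid buffer keeps the liberated catechol protonated and so protects it from oxidation. The alkene and the benzylic ether bonds are inert to these conditions.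

## Compound list

1 | methyl (2R)-2,3-dihydroxypropanoate | COC(=O)[C@@H](CO)O | starting material
2 | methyl (2R)-3-[(tert-butyldiphenylsilyl)oxy]-2-hydroxypropanoate | COC(=O)[C@@H](CO[Si](c1ccccc1)(c1ccccc1)C(C)(C)C)O | intermediate
3 | 5-bromo-2-hydroxybenzaldehyde | O=Cc1cc(Br)ccc1O | starting material
4 | methyl (2S)-2-(4-bromo-2-formylphenoxy)-3-[(tert-butyldiphenylsilyl)oxy]propanoate | COC(=O)[C@H](CO[Si](c1ccccc1)(c1ccccc1)C(C)(C)C)Oc1ccc(Br)cc1C=O | intermediate
5 | methyl (2S)-2-[4-bromo-2-(formyloxy)phenoxy]-3-[(tert-butyldiphenylsilyl)oxy]propanoate | COC(=O)[C@H](CO[Si](c1ccccc1)(c1ccccc1)C(C)(C)C)Oc1ccc(Br)cc1OC=O | intermediate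
6 | methyl (2S)-2-(4-bromo-2-hydroxyphenoxy)-3-[(tert-butyldiphenylsilyl)oxy]propanoate | COC(=O)[C@H](CO[Si](c1ccccc1)(c1ccccc1)C(C)(C)C)Oc1ccc(Br)cc1O | intermediate
7 | (3S)-7-bromo-3-{[(tert-butyldiphenylsilyl)oxy]methyl}-2,3-dihydro-1,4-benzodioxin-2-ol (C2 anomers) | Brc1ccc2c(c1)OC(O)[C@H](CO[Si](c1ccccc1)(c1ccccc1)C(C)(C)C)O2 | intermediate
8 | 4-bromobenzene-1,2-diol | Oc1ccc(Br)cc1O | starting material
9 | 4-bromo-1,2-bis[(tert-butyldimethylsilyl)oxy]benzene | Brc1ccc(O[Si](C)(C)C(C)(C)C)c(O[Si](C)(C)C(C)(C)C)c1 | intermediate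
10 | (3S)-7-bromo-2-chloro-3-{[(tert-butyldiphenylsilyl)oxy]methyl}-2,3-dihydro-1,4-benzodioxine (C2 anomers) | Brc1ccc2c(c1)OC(Cl)[C@H](CO[Si](c1ccccc1)(c1ccccc1)C(C)(C)C)O2 | intermediate
11 | {3,4-bis[(tert-butyldimethylsilyl)oxy]phenyl}lithium | [Li]c1ccc(O[Si](C)(C)C(C)(C)C)c(O[Si](C)(C)C(C)(C)C)c1 | intermediate
12 | {3,4-bis[(tert-butyldimethylsilyl)oxy]phenyl}zinc chloride | Cl[Zn]c1ccc(O[Si](C)(C)C(C)(C)C)c(O[Si](C)(C)C(C)(C)C)c1 | intermediate
13 | (2S,3S)-6-bromo-3-{3,4-bis[(tert-butyldimethylsilyl)oxy]phenyl}-2-{[(tert-butyldiphenylsilyl)oxy]methyl}-2,3-dihydro-1,4-benzodioxine | Brc1ccc2c(c1)O[C@@H](c1ccc(O[Si](C)(C)C(C)(C)C)c(O[Si](C)(C)C(C)(C)C)c1)[C@H](CO[Si](c1ccccc1)(c1ccccc1)C(C)(C)C)O2 | intermediate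
14 | methyl (2S)-2,3-dihydroxypropanoate | COC(=O)[C@H](CO)O | starting material
15 | methyl (2S)-3-[(tert-butyldiphenylsilyl)oxy]-2-hydroxypropanoate | COC(=O)[C@H](CO[Si](c1ccccc1)(c1ccccc1)C(C)(C)C)O | intermediate
16 | methyl (2R)-2-(4-bromo-2-formylphenoxy)-3-[(tert-butyldiphenylsilyl)oxy]propanoate | COC(=O)[C@@H](CO[Si](c1ccccc1)(c1ccccc1)C(C)(C)C)Oc1ccc(Br)cc1C=O | intermediate
17 | methyl (2R)-2-[4-bromo-2-(formyloxy)phenoxy]-3-[(tert-butyldiphenylsilyl)oxy]propanoate | COC(=O)[C@@H](CO[Si](c1ccccc1)(c1ccccc1)C(C)(C)C)Oc1ccc(Br)cc1OC=O | intermediate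
18 | methyl (2R)-2-(4-bromo-2-hydroxyphenoxy)-3-[(tert-butyldiphenylsilyl)oxy]propanoate | COC(=O)[C@@H](CO[Si](c1ccccc1)(c1ccccc1)C(C)(C)C)Oc1ccc(Br)cc1O | intermediate
19 | (3R)-7-bromo-3-{[(tert-butyldiphenylsilyl)oxy]methyl}-2,3-dihydro-1,4-benzodioxin-2-ol (C2 anomers) | Brc1ccc2c(c1)OC(O)[C@@H](CO[Si](c1ccccc1)(c1ccccc1)C(C)(C)C)O2 | intermediate
20 | (3R)-7-bromo-2-chloro-3-{[(tert-butyldiphenylsilyl)oxy]methyl}-2,3-dihydro-1,4-benzodioxine (C2 anomers) | Brc1ccc2c(c1)OC(Cl)[C@@H](CO[Si](c1ccccc1)(c1ccccc1)C(C)(C)C)O2 | intermediate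
21 | [(2S,3S)-3-{3,4-bis[(tert-butyldimethylsilyl)oxy]phenyl}-2-{[(tert-butyldiphenylsilyl)oxy]methyl}-2,3-dihydro-1,4-benzodioxin-6-yl]lithium | [Li]c1ccc2c(c1)O[C@@H](c1ccc(O[Si](C)(C)C(C)(C)C)c(O[Si](C)(C)C(C)(C)C)c1)[C@H](CO[Si](c1ccccc1)(c1ccccc1)C(C)(C)C)O2 | intermediate
22 | [(2S,3S)-3-{3,4-bis[(tert-butyldimethylsilyl)oxy]phenyl}-2-{[(tert-butyldiphenylsilyl)oxy]methyl}-2,3-dihydro-1,4-benzodioxin-6-yl]zinc chloride | Cl[Zn]c1ccc2c(c1)O[C@@H](c1ccc(O[Si](C)(C)C(C)(C)C)c(O[Si](C)(C)C(C)(C)C)c1)[C@H](CO[Si](c1ccccc1)(c1ccccc1)C(C)(C)C)O2 | intermediate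
23 | (2R,3R)-6-bromo-3-[(2S,3S)-3-{3,4-bis[(tert-butyldimethylsilyl)oxy]phenyl}-2-{[(tert-butyldiphenylsilyl)oxy]methyl}-2,3-dihydro-1,4-benzodioxin-6-yl]-2-{[(tert-butyldiphenylsilyl)oxy]methyl}-2,3-dihydro-1,4-benzodioxine | Brc1ccc2c(c1)O[C@H](c1ccc3c(c1)O[C@@H](c1ccc(O[Si](C)(C)C(C)(C)C)c(O[Si](C)(C)C(C)(C)C)c1)[C@H](CO[Si](c1ccccc1)(c1ccccc1)C(C)(C)C)O3)[C@@H](CO[Si](c1ccccc1)(c1ccccc1)C(C)(C)C)O2 | intermediate
24 | (2E)-3-(tributylstannyl)prop-2-en-1-ol | OC/C=C/[Sn](CCCC)(CCCC)CCCC | starting material
25 | (2E)-3-{(2R,3R)-3-[(2S,3S)-3-{3,4-bis[(tert-butyldimethylsilyl)oxy]phenyl}-2-{[(tert-butyldiphenylsilyl)oxy]methyl}-2,3-dihydro-1,4-benzodioxin-6-yl]-2-{[(tert-butyldiphenylsilyl)oxy]methyl}-2,3-dihydro-1,4-benzodioxin-6-yl}prop-2-en-1-ol | OC/C=C/c1ccc2c(c1)O[C@H](c1ccc3c(c1)O[C@@H](c1ccc(O[Si](C)(C)C(C)(C)C)c(O[Si](C)(C)C(C)(C)C)c1)[C@H](CO[Si](c1ccccc1)(c1ccccc1)C(C)(C)C)O3)[C@@H](CO[Si](c1ccccc1)(c1ccccc1)C(C)(C)C)O2 | intermediate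
26 | (2E)-3-{(2R,3R)-3-[(2S,3S)-3-(3,4-dihydroxyphenyl)-2-(hydroxymethyl)-2,3-dihydro-1,4-benzodioxin-6-yl]-2-(hydroxymethyl)-2,3-dihydro-1,4-benzodioxin-6-yl}prop-2-en-1-ol | OC/C=C/c1ccc2c(c1)O[C@H](c1ccc3c(c1)O[C@@H](c1ccc(O)c(O)c1)[C@H](CO)O3)[C@@H](CO)O2 | target

## Step count and least certain steps

Total step count: 13. Longest linear sequence: 8 steps (steps 1, 2, 3, 4, 6, 11, 12 and 13).

**Step 11 (key step).** Three processes are the most likely to fail. Elimination (loss of HCl from 20, or of the C8' proton from the oxocarbenium ion) may outrun aryl transfer and would also erase C8'. Facial selectivity of aryl transfer may be poor, because the cation is nearly planar and stereoelectronic (axial) attack and steric approach need not agree. Lithium–bromine exchange on the large bromide 13 may be incomplete, or the organometallic may be protonated.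

The fallback makes the same C–C bond on the open-chain aldehyde and closes ring D afterwards. It sets out from 19 and 13. Lactol 19 is deprotonated with one equivalent of i-PrMgCl in THF at −78 °C so that it opens to the magnesium phenoxide aldehyde. Aryllithium 21, made from 13 with n-BuLi as before, is added and should give the open-chain phenol diol F1 as a mixture of C7' epimers. Catalytic camphorsulfonic acid in CH2Cl2 at 0 °C to rt should then ionise the benzylic alcohol to the cation stabilised by O4' of ring B, and the ortho phenol O3 captures it. Because this closure is reversible, both epimers should converge on the trans ring, and the route is rejoined at 23. The same acid treatment could be applied to a mixture of ring D epimers from step 11 itself.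

**Step 6.** This is the same substitution in the ring E series and carries the same risks of elimination and poor facial selectivity; here the benzylic position is activated only by a silyloxy group. The fallback sets out from 7 and 9. Aryllithium 11 (2.2 equiv, THF, −78 °C) is added to lactol 7 to give the open-chain phenol diol F2, and acid-catalysed cyclodehydration as above returns to 13.

**Step 2.** At the hindered secondary centre, elimination of the oxyphosphonium intermediate towards the silyloxyacrylate or a slow SN2 step may lower conversion and stereochemical fidelity. The fallback sets out from 2. Tf2O and 2,6-lutidine in CH2Cl2 at −78 °C give the triflate F3. Displacement by the potassium phenoxide of 3 (K2CO3, MeCN, 0 °C) with inversion returns to 4.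

**Step 4.** Over-reduction past the aldehyde level, or epimerisation at C8'' while the free aldehyde is present during work-up, are the likely failures. The fallback sets out from 6. Acid-catalysed lactonisation (camphorsulfonic acid cat., toluene, 80 °C, with removal of methanol) gives the lactone F4. One equivalent of i-Bu2AlH at −78 °C should reduce it to the lactol and return to 7.

**Step 12.** Slow oxidative addition into the electron-rich aryl bromide may let protodestannylation or homocoupling of the stannane compete, and long heating may cost aryl silyl ethers. The fallback sets out from 23. A Heck reaction with methyl acrylate (Pd(OAc)2, P(o-tol)3, Et3N, DMF, 100 °C) gives the cinnamate F5. Reduction with i-Bu2AlH in CH2Cl2 at −78 °C returns to 25.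

Steps 8 and 10 are the mirror images of steps 2 and 4 and carry the same risks.

## Further compounds

F1 | step 11 | 5-bromo-2-{[(2R)-1-[(2S,3S)-3-{3,4-bis[(tert-butyldimethylsilyl)oxy]phenyl}-2-{[(tert-butyldiphenylsilyl)oxy]methyl}-2,3-dihydro-1,4-benzodioxin-6-yl]-3-[(tert-butyldiphenylsilyl)oxy]-1-hydroxypropan-2-yl]oxy}phenol (C1 epimers) | Oc1cc(Br)ccc1O[C@H](CO[Si](c1ccccc1)(c1ccccc1)C(C)(C)C)C(O)c1ccc2c(c1)O[C@@H](c1ccc(O[Si](C)(C)C(C)(C)C)c(O[Si](C)(C)C(C)(C)C)c1)[C@H](CO[Si](c1ccccc1)(c1ccccc1)C(C)(C)C)O2
F2 | step 6 | 5-bromo-2-{[(2S)-1-{3,4-bis[(tert-butyldimethylsilyl)oxy]phenyl}-3-[(tert-butyldiphenylsilyl)oxy]-1-hydroxypropan-2-yl]oxy}phenol (C1 epimers) | Oc1cc(Br)ccc1O[C@@H](CO[Si](c1ccccc1)(c1ccccc1)C(C)(C)C)C(O)c1ccc(O[Si](C)(C)C(C)(C)C)c(O[Si](C)(C)C(C)(C)C)c1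
F3 | step 2 | methyl (2R)-3-[(tert-butyldiphenylsilyl)oxy]-2-{[(trifluoromethyl)sulfonyl]oxy}propanoate | COC(=O)[C@@H](CO[Si](c1ccccc1)(c1ccccc1)C(C)(C)C)OS(=O)(=O)C(F)(F)F
F4 | step 4 | (3S)-7-bromo-3-{[(tert-butyldiphenylsilyl)oxy]methyl}-1,4-benzodioxin-2(3H)-one | Brc1ccc2c(c1)OC(=O)[C@H](CO[Si](c1ccccc1)(c1ccccc1)C(C)(C)C)O2
F5 | step 12 | methyl (2E)-3-{(2R,3R)-3-[(2S,3S)-3-{3,4-bis[(tert-butyldimethylsilyl)oxy]phenyl}-2-{[(tert-butyldiphenylsilyl)oxy]methyl}-2,3-dihydro-1,4-benzodioxin-6-yl]-2-{[(tert-butyldiphenylsilyl)oxy]methyl}-2,3-dihydro-1,4-benzodioxin-6-yl}prop-2-enoate | COC(=O)/C=C/c1ccc2c(c1)O[C@H](c1ccc3c(c1)O[C@@H](c1ccc(O[Si](C)(C)C(C)(C)C)c(O[Si](C)(C)C(C)(C)C)c1)[C@H](CO[Si](c1ccccc1)(c1ccccc1)C(C)(C)C)O3)[C@@H](CO[Si](c1ccccc1)(c1ccccc1)C(C)(C)C)O2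
A1 | alternative 1 | [(2R,3R)-3-{3,4-bis[(tert-butyldimethylsilyl)oxy]phenyl}oxiran-2-yl]methanol | OC[C@H]1O[C@@H]1c1ccc(O[Si](C)(C)C(C)(C)C)c(O[Si](C)(C)C(C)(C)C)c1
A2 | alternative 2 | (2E)-3-[(2S,3S)-3-(3,4-dihydroxyphenyl)-2-(hydroxymethyl)-2,3-dihydro-1,4-benzodioxin-6-yl]prop-2-en-1-ol | OC/C=C/c1ccc2c(c1)O[C@@H](c1ccc(O)c(O)c1)[C@H](CO)O2
A3 | alternative 2 | (2E)-3-(3,4-dihydroxyphenyl)prop-2-en-1-ol (caffeyl alcohol) | OC/C=C/c1ccc(O)c(O)c1
A4 | alternative 3 | methyl 3-{3,4-bis[(tert-butyldimethylsilyl)oxy]phenyl}-2-[2-bromo-4-(1,3-dioxolan-2-yl)phenoxy]-3-oxopropanoate (racemic) | COC(=O)C(Oc1ccc(cc1Br)C1OCCO1)C(=O)c1ccc(O[Si](C)(C)C(C)(C)C)c(O[Si](C)(C)C(C)(C)C)c1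
A5 | alternative 3 | methyl (2R,3S)-3-{3,4-bis[(tert-butyldimethylsilyl)oxy]phenyl}-2-[2-bromo-4-(1,3-dioxolan-2-yl)phenoxy]-3-hydroxypropanoate | O[C@@H](c1ccc(O[Si](C)(C)C(C)(C)C)c(O[Si](C)(C)C(C)(C)C)c1)[C@H](C(=O)OC)Oc1ccc(cc1Br)C1OCCO1
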